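A leftover first: dusk ends with about 0.0125 M of partner unspent, if one partner goes into each target, so substrate is the limiting reagent and I keep the ledger in substrate.

| flask | substrate | partner | capture agent | remark | time |
|---|---|---|---|---|---|
| dusk | 0.050 M | 1.2 equiv | 2.5 mM | run made earlier |  |
| autumn | 0.025 M | 1.2 equiv | 2.5 mM | run made earlier |  |
| winter | 0.038 M | 1.2 equiv | 2.5 mM | run made earlier |  |
| birch | 0.050 M | 1.20 equiv | 2.50 mM | everything together at the start | 12 h |
| maple | 0.050 M (fed, over 8.0 h) | 1.20 equiv | 2.50 mM | all else is in the flask from the start; the feed brings no volume worth counting | 12 h |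
| larch | 0.050 M | 1.20 equiv (fed, over 8.0 h) | 2.50 mM | all else is in the flask from the start; the feed brings no volume worth counting | 12 h |

| run | time / h | target / % | substrate / % |
|---|---|---|---|
| dusk | 1.00 | 69 | 20 |
| dusk | 1.50 | 86 | 8 |
| dusk | 2.50 | 89 | 3 |
| dusk | 4.00 | 92 | 0 |
| dusk | 8.00 | 93 | 0 |
| dusk | 12.0 | 95 | 1 |
| autumn | 1.33 | 73 | 13 |
| autumn | 2.50 | 86 | 2 |
| autumn | 4.00 | 89 | 0 |
| autumn | 5.00 | 88 | 1 |
| autumn | 6.00 | 94 | 0 |
| autumn | 8.00 | 90 | 0 |
| winter | 1.33 | 75 | 12 |
| winter | 2.50 | 90 | 1 |
| winter | 4.00 | 89 | 2 |
| winter | 5.00 | 92 | 0 |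
| winter | 6.00 | 92 | 0 |
| winter | 8.00 | 93 | 1 |

(each reading ± 1.5 percentage points)



1. the best flask by amount of target, in percent of the substrate charged; "all alike" if 1.5 percentage points covers them all (birch / maple / larch / all alike)
2. amount of target at the end, in percent of the substrate charged, birch
3. amount of target at the end, in percent of the substrate charged, maple
4. amount of target at the end, in percent of the substrate charged, larch

1. Exit from substrate. In dusk, 20 % of the substrate stands at 1.00 h, which reads as a first-order constant k = 1.61 h⁻¹. Autumn reads 1.53 h⁻¹ with half the partner concentration of dusk, and winter reads 1.59 h⁻¹. So substrate leaves on its own clock, with lifetime τ = 1/k = 0.621 h.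

2. In transit. At 1.00 h in dusk, substrate and target together read 89.0 %, so I book the rest in two parts: an intermediate on its way, and a loss that the closing entry sizes.

3. Closing entry. Dusk levels off near 93.3 % target, a reading, and the remainder is a loss I cannot yet name.

4. Larch. I carry one quantity: a = 0.0932, the equivalents of partner fed during one substrate lifetime. The lifetime is much shorter than the feed, 0.621 h against 8.0 h.

5. My reckoning. After 3 lifetimes in larch, substrate is down to 4.98 %, while the partner fed equals 28.0 % of the substrate charged. If the intermediate cannot wait, larch gives about 28.0 % target. I put birch near the dusk plateau and maple no lower.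

6. The forecast says all alike, with 93.5 % for birch, 93.5 % for maple and 92.5 % for larch, on the ground that “intermediate piles up awaiting partner”. On larch it and I part.

    partner → decomposition product (k = 5.10 × 10⁻⁷ s⁻¹)
    open intermediate + capture agent → trapped intermediate (k = 0.00560 M⁻¹ s⁻¹)
    partner + open intermediate → target (k = 0.120 M⁻¹ s⁻¹)
    substrate → open intermediate (k = 4.40 × 10⁻⁴ s⁻¹)
    2 open intermediate → homo product (k = 0.0710 M⁻¹ s⁻¹)

The best flask is maple: birch gives 93.7 %, maple 97.6 % and larch 26.8 %, which is 66 percentage points below the forecast. At 12.0 h, larch holds 72.2 % of its substrate as homo product, against 5.91 % in birch. For larch, 3a stands at 28.0 %. The neighbour of larch with 3.00 equiv of partner has a = 0.233, so 3a there is 69.9 %, and that flask gives 46.7 % target.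

(The runs are simulated for substances that don't exist.)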